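**Retrosynthetic overview**

- The strategy rests on the methine carbon that carries C6 of ring A (chroman with 2-methylbutanoyl at C8), C6 of ring B (chroman with isobutyryl at C8), the first CH2 of the 5-methylhexyl chain and one hydrogen. With boron in place of that hydrogen it is the boron-bearing carbon of a 1-(ring B aryl)vinyl boronate.
- Key disconnection: the methine–C6(ring A) bond and the bond between chain carbons 1 and 2 are made together from a ring B 1-arylvinyl pinacol boronate, a ring A C6 aryllithium and 1-iodo-4-methylpentane by nickel-catalysed conjunctive coupling. The C–B bond is then exchanged for C–H with retention.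
- The acyl groups come last: isobutyryl at C8 of ring B by directed lithiation, then (R)-2-methylbutanoyl at C8 of ring A by Friedel–Crafts acylation. A chlorine at C8 of ring A makes the two aryl groups different, leaves ring B with the only aromatic C–H, blocks ring A until the end and is then removed by hydrogenolysis.
- Both aryl partners come from one chroman and one C6 bromide. The dihydropyran ring is closed first (phloroglucinol and 2-methylbut-3-en-2-ol), and a single lithiation between two methoxymethyl (MOM) ethers followed by bromination marks C6. The bromide goes to ring B through its Grignard reagent and to ring A by chlorination at C8. No ring is formed after step 1.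

Key step: step 9

Assumption: the sense of induction of the nickel–diamine catalyst on a 1-arylvinyl boronate is not established, so the (S,S) diamine is written and its enantiomer is taken if a test coupling gives the mirror-image boronate; (R)-2-methylbutanoic acid is taken as a purchasable material.

**Route**

Step 1
Reactants: 1 phloroglucinol; 2 2-methylbut-3-en-2-ol
Product: 4 2,2-dimethylchroman-5,7-diol, via C-prenylphloroglucinol 3 (not isolated)
Conditions: BF3·OEt2, 1,4-dioxane, rt, 1 in excess
Reagents that add atoms: none
Why: Friedel–Crafts C-prenylation of the symmetrical triol by the allylic cation, then acid-catalysed Markovnikov addition of the neighbouring phenol to the trisubstituted alkene, should close the dihydropyran ring, and the symmetry of 1 allows only one chroman.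

Step 2
Reactants: 4 2,2-dimethylchroman-5,7-diol
Product: 5 5,7-bis(methoxymethoxy)-2,2-dimethylchroman
Conditions: MOMCl, i-Pr2NEt, CH2Cl2, 0 °C → rt
Reagents that add atoms: chloromethyl methyl ether, COCCl
Why: O-alkylation of both phenols (Williamson-type acetal formation) should give the bis-MOM ether needed for directed metalation.

Step 3
Reactants: 5 5,7-bis(methoxymethoxy)-2,2-dimethylchroman
Product: 7 6-bromo-5,7-bis(methoxymethoxy)-2,2-dimethylchroman, via C6 aryllithium 6 (not isolated)
Conditions: n-BuLi, THF, 0 °C; then BrCCl2CCl2Br, −78 °C → rt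
Reagents that add atoms: 1,2-dibromo-1,1,2,2-tetrachloroethane, BrC(Cl)(Cl)C(Cl)(Cl)Br
Why: Directed ortho-metalation should take place at C6, which lies between two chelating MOM ethers (the C5 ether is held toward C6 by the C4 methylene), in preference to C8, and bromine transfer from the positive-bromine donor fixes the halogen there; any minor C8 isomer is removed once at this bromide, from which both aryl partners are then made.

Step 4
Reactants: 7 6-bromo-5,7-bis(methoxymethoxy)-2,2-dimethylchroman
Product: 9 1-[5,7-bis(methoxymethoxy)-2,2-dimethylchroman-6-yl]ethan-1-one, via arylmagnesium bromide 8 (not isolated)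
Conditions: Mg turnings (activated with a crystal of I2), LiCl, THF, rt → 40 °C; then MeC(O)N(OMe)Me, 0 °C → rt; aq. NH4Cl
Reagents that add atoms: N-methoxy-N-methylacetamide, CON(C)C(C)=O
Why: LiCl-assisted magnesium insertion into the aryl bromide (Grignard formation) tolerates the MOM ethers, and Weinreb amide acylation stops at the ketone because the chelated tetrahedral adduct only collapses on work-up.

Step 5
Reactants: 9 1-[5,7-bis(methoxymethoxy)-2,2-dimethylchroman-6-yl]ethan-1-one
Product: 11 1-[5,7-bis(methoxymethoxy)-2,2-dimethylchroman-6-yl]vinyl trifluoromethanesulfonate, via potassium enolate 10 (not isolated)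
Conditions: KN(SiMe3)2, THF, −78 °C; then PhNTf2, −78 → 0 °C; aq. NH4Cl
Reagents that add atoms: N-phenylbis(trifluoromethanesulfonimide), O=S(=O)(N(c1ccccc1)S(=O)(=O)C(F)(F)F)C(F)(F)F
Why: Enolate formation at the only enolisable position and O-sulfonylation (enol triflate synthesis) should give the 1-arylvinyl triflate.

Step 6
Reactants: 11 1-[5,7-bis(methoxymethoxy)-2,2-dimethylchroman-6-yl]vinyl trifluoromethanesulfonate
Product: 12 2-{1-[5,7-bis(methoxymethoxy)-2,2-dimethylchroman-6-yl]vinyl}-4,4,5,5-tetramethyl-1,3,2-dioxaborolane
Conditions: B2pin2, PdCl2(PPh3)2 (3 mol%), PPh3, KOPh, toluene, 50 °C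
Reagents that add atoms: bis(pinacolato)diboron, CC1(C)OB(OC1(C)C)B1OC(C)(C)C(C)(C)O1
Why: Miyaura borylation of an alkenyl triflate (oxidative addition to zerovalent palladium, phenoxide-assisted transmetalation, reductive elimination) should place boron on the internal alkene carbon without moving the double bond.

Step 7
Reactants: 7 6-bromo-5,7-bis(methoxymethoxy)-2,2-dimethylchroman
Product: 13 6-bromo-8-chloro-5,7-bis(methoxymethoxy)-2,2-dimethylchroman
Conditions: NCS, MeCN, rt, dark
Reagents that add atoms: N-chlorosuccinimide, O=C1CCC(=O)N1Cl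
Why: Electrophilic aromatic chlorination should occur at C8, the only unsubstituted ring position and activated by three oxygen substituents, under neutral conditions that leave the acetals intact.

Step 8
Reactants: 14 1-bromo-4-methylpentane
Product: 15 1-iodo-4-methylpentane
Conditions: NaI, acetone, reflux
Reagents that add atoms: sodium iodide, [Na+].[I-]
Why: Finkelstein SN2 halide exchange at a primary carbon is driven by precipitation of NaBr.

Step 9
Reactants: 13 6-bromo-8-chloro-5,7-bis(methoxymethoxy)-2,2-dimethylchroman; 12 ring B 1-arylvinyl pinacol boronate; 15 1-iodo-4-methylpentane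
Product: 18 2-[(1R)-1-[8-chloro-5,7-bis(methoxymethoxy)-2,2-dimethylchroman-6-yl]-1-[5,7-bis(methoxymethoxy)-2,2-dimethylchroman-6-yl]-6-methylheptyl]-4,4,5,5-tetramethyl-1,3,2-dioxaborolane, via ring A aryllithium 16 (not isolated), via boron ate complex 17 (not isolated)
Conditions: 13, t-BuLi (2.0 equiv), Et2O, −78 °C; 12 in THF, −78 → 0 °C; then NiBr2(dme) (10 mol%), (S,S)-N,N'-dimethyl-1,2-diphenylethane-1,2-diamine (12 mol%), 15 (1.5 equiv), THF, 0 °C → rt
Reagents that add atoms: none
Why: Proposed new method: the closest known reaction type is the nickel-catalysed enantioselective conjunctive cross-coupling of vinylboron ate complexes with alkyl iodides, which gives secondary boronic esters from unsubstituted vinyl boronates, and it is extended here to a 1-arylvinyl boronate and a di-ortho-substituted migrating aryl group so that a fully substituted boron-bearing carbon results. Bromine–lithium exchange at C6 of 13 (the chlorine is inert at −78 °C and not ortho to lithium) gives 16, which adds to boron of 12 to form ate complex 17; the alkyl–nickel species formed from 15 and low-valent nickel binds the alkene of 17 and triggers a 1,2-metallate shift in which the ring A aryl group moves from boron to the internal alkene carbon anti to nickel, and reductive elimination then joins the terminal alkene carbon to C1 of the 4-methylpentyl group. No ring is closed. The new stereocentre is set in the metallate shift by the alkene face that the chiral diamine–nickel complex binds, and the two faces differ by the ring B aryl group against the boronate, so the catalyst does not have to tell the two similar aryl groups apart. The step needs chemoselectivity for the alkyl iodide over the hindered electron-rich aryl chloride, which should not add to the nickel–diamine catalyst at room temperature, and migration of the aryl group in preference to a pinacol oxygen, which the electron-rich ring A aryl group favours.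

Step 10
Reactants: 18 (R)-tertiary diarylalkyl pinacol boronate
Product: 19 8-chloro-6-[(1R)-1-[5,7-bis(methoxymethoxy)-2,2-dimethylchroman-6-yl]-6-methylheptyl]-5,7-bis(methoxymethoxy)-2,2-dimethylchroman
Conditions: CsF (1.5 equiv), H2O (1.1 equiv), 1,4-dioxane, 45 °C
Reagents that add atoms: none
Why: Stereoretentive protodeboronation of a tertiary diarylalkyl boronic ester: fluoride forms the boronate complex and water protonates the C–B bond from the front, so hydrogen should take the place of boron with retention.

Step 11
Reactants: 19 (R)-diarylalkane with chlorine at C8 of ring A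
Product: 21 1-[6-[(1R)-1-[8-chloro-5,7-bis(methoxymethoxy)-2,2-dimethylchroman-6-yl]-6-methylheptyl]-5,7-bis(methoxymethoxy)-2,2-dimethylchroman-8-yl]-2-methylpropan-1-one, via ring B C8 aryllithium 20 (not isolated)
Conditions: n-BuLi, TMEDA, THF, −20 → 0 °C; then i-PrC(O)N(OMe)Me, −78 °C → rt; aq. NH4Cl
Reagents that add atoms: N-methoxy-N-methylisobutyramide, CON(C)C(=O)C(C)C
Why: Directed ortho-metalation can only occur at C8 of ring B, the single aromatic C–H left in the molecule and flanked by a MOM ether and the ring oxygen (ring A is fully substituted, and the crowded methine between twisted electron-rich aryl groups should not be deprotonated), and Weinreb amide acylation gives the ketone.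

Step 12
Reactants: 21 ring B isobutyryl ketone with four MOM ethers
Product: 22 1-[6-[(1R)-1-(8-chloro-5,7-dihydroxy-2,2-dimethylchroman-6-yl)-6-methylheptyl]-5,7-dihydroxy-2,2-dimethylchroman-8-yl]-2-methylpropan-1-one
Conditions: 3 M aq. HCl, MeOH, 45 °C
Reagents that add atoms: none
Why: Acid-catalysed acetal cleavage with methanol should free all four phenols, while the acylated ring B and the chlorinated ring A resist ipso-protonation, which protects the diarylmethine bond and its configuration.

Step 13
Reactants: 22 chlorinated tetraphenol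
Product: 23 1-[6-[(1S)-1-(5,7-dihydroxy-2,2-dimethylchroman-6-yl)-6-methylheptyl]-5,7-dihydroxy-2,2-dimethylchroman-8-yl]-2-methylpropan-1-one (same spatial arrangement; the descriptor changes because ring B now ranks above ring A)
Conditions: H2 (1 atm), 10% Pd/C, Et3N, MeOH, rt
Reagents that add atoms: none
Why: Catalytic hydrodechlorination of the aryl chloride over palladium with an amine as HCl acceptor should free C8 of ring A without touching the hydrogen-bonded aryl ketone or the chroman ethers.

Step 14
Reactants: 24 (R)-2-methylbutanoic acid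
Product: 25 (R)-2-methylbutanoyl chloride
Conditions: (COCl)2, cat. DMF, CH2Cl2, 0 °C → rt, used directly
Reagents that add atoms: oxalyl chloride, O=C(Cl)C(Cl)=O
Why: Acid chloride formation through the chloroiminium species at low temperature and without base should not enolise the α-stereocentre.

Step 15
Reactants: 23 tetraphenol with free C8 on ring A; 25 (R)-2-methylbutanoyl chloride
Product: 26 (2R)-1-[6-[(1R)-1-[5,7-dihydroxy-2,2-dimethyl-8-(2-methylpropanoyl)chroman-6-yl]-6-methylheptyl]-5,7-dihydroxy-2,2-dimethylchroman-8-yl]-2-methylbutan-1-one (CNP0287681.1)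
Conditions: AlCl3 (5 equiv), PhNO2–CH2Cl2, 0 °C → rt; then ice-cold 1 M HCl
Reagents that add atoms: none
Why: Friedel–Crafts acylation can only take place at C8 of ring A, the one free aromatic position (ring B is fully substituted and deactivated by its ketone), any O-acyl product should undergo Fries shift under the same conditions, and the low temperature and absence of base should limit ketene formation so that the (R) acyl centre is carried over.

**Compound list**

1 | phloroglucinol | Oc1cc(O)cc(O)c1 | starting material
2 | 2-methylbut-3-en-2-ol | CC(C)(O)C=C | starting material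
3 | 2-(3-methylbut-2-en-1-yl)benzene-1,3,5-triol | CC(C)=CCc1c(O)cc(O)cc1O | intermediate (not isolated)
4 | 2,2-dimethylchroman-5,7-diol | CC1(C)CCc2c(O)cc(O)cc2O1 | intermediate
5 | 5,7-bis(methoxymethoxy)-2,2-dimethylchroman | CC1(C)CCc2c(OCOC)cc(OCOC)cc2O1 | intermediate
6 | [5,7-bis(methoxymethoxy)-2,2-dimethylchroman-6-yl]lithium | [Li]c1c(OCOC)cc2OC(C)(C)CCc2c1OCOC | intermediate (not isolated)
7 | 6-bromo-5,7-bis(methoxymethoxy)-2,2-dimethylchroman | Brc1c(OCOC)cc2OC(C)(C)CCc2c1OCOC | intermediate
8 | [5,7-bis(methoxymethoxy)-2,2-dimethylchroman-6-yl]magnesium bromide | Br[Mg]c1c(OCOC)cc2OC(C)(C)CCc2c1OCOC | intermediate (not isolated)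
9 | 1-[5,7-bis(methoxymethoxy)-2,2-dimethylchroman-6-yl]ethan-1-one | CC(=O)c1c(OCOC)cc2OC(C)(C)CCc2c1OCOC | intermediate
10 | potassium enolate of 9 | [K+].[O-]C(=C)c1c(OCOC)cc2OC(C)(C)CCc2c1OCOC | intermediate (not isolated)
11 | 1-[5,7-bis(methoxymethoxy)-2,2-dimethylchroman-6-yl]vinyl trifluoromethanesulfonate | C=C(OS(=O)(=O)C(F)(F)F)c1c(OCOC)cc2OC(C)(C)CCc2c1OCOC | intermediate
12 | ring B 1-arylvinyl pinacol boronate | C=C(B1OC(C)(C)C(C)(C)O1)c1c(OCOC)cc2OC(C)(C)CCc2c1OCOC | intermediate
13 | 6-bromo-8-chloro-5,7-bis(methoxymethoxy)-2,2-dimethylchroman | Brc1c(OCOC)c(Cl)c2OC(C)(C)CCc2c1OCOC | intermediate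
14 | 1-bromo-4-methylpentane | CC(C)CCCBr | starting material
15 | 1-iodo-4-methylpentane | CC(C)CCCI | intermediate
16 | [8-chloro-5,7-bis(methoxymethoxy)-2,2-dimethylchroman-6-yl]lithium (ring A aryllithium) | [Li]c1c(OCOC)c(Cl)c2OC(C)(C)CCc2c1OCOC | intermediate (not isolated)
17 | lithium (ring A aryl)[1-(ring B aryl)vinyl](pinacolato)borate | [Li+].C=C(c1c(OCOC)cc2OC(C)(C)CCc2c1OCOC)[B-]1(c2c(OCOC)c(Cl)c3OC(C)(C)CCc3c2OCOC)OC(C)(C)C(C)(C)O1 | intermediate (not isolated)
18 | (R)-tertiary diarylalkyl pinacol boronate | CC(C)CCCC[C@@](B1OC(C)(C)C(C)(C)O1)(c1c(OCOC)c(Cl)c2OC(C)(C)CCc2c1OCOC)c1c(OCOC)cc2OC(C)(C)CCc2c1OCOC | intermediate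
19 | (R)-diarylalkane, four MOM ethers, chlorine at C8 of ring A | CC(C)CCCC[C@@H](c1c(OCOC)c(Cl)c2OC(C)(C)CCc2c1OCOC)c1c(OCOC)cc2OC(C)(C)CCc2c1OCOC | intermediate
20 | ring B C8 aryllithium of 19 | CC(C)CCCC[C@@H](c1c(OCOC)c(Cl)c2OC(C)(C)CCc2c1OCOC)c1c(OCOC)c([Li])c2OC(C)(C)CCc2c1OCOC | intermediate (not isolated)
21 | (R)-ring B isobutyryl ketone, four MOM ethers | CC(C)CCCC[C@@H](c1c(OCOC)c(Cl)c2OC(C)(C)CCc2c1OCOC)c1c(OCOC)c(C(=O)C(C)C)c2OC(C)(C)CCc2c1OCOC | intermediate
22 | (R)-chlorinated tetraphenol | CC(C)CCCC[C@@H](c1c(O)c(Cl)c2OC(C)(C)CCc2c1O)c1c(O)c(C(=O)C(C)C)c2OC(C)(C)CCc2c1O | intermediate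
23 | (S)-tetraphenol with free C8 on ring A | CC(C)CCCC[C@@H](c1c(O)cc2OC(C)(C)CCc2c1O)c1c(O)c(C(=O)C(C)C)c2OC(C)(C)CCc2c1O | intermediate
24 | (R)-2-methylbutanoic acid | CC[C@@H](C)C(=O)O | starting material
25 | (R)-2-methylbutanoyl chloride | CC[C@@H](C)C(=O)Cl | intermediate
26 | CNP0287681.1 | CC[C@@H](C)C(=O)c1c(O)c([C@H](CCCCC(C)C)c2c(O)c3c(c(C(=O)C(C)C)c2O)OC(C)(C)CC3)c(O)c2c1OC(C)(C)CC2 | target

**Step count**

Total: 15 steps. Longest linear sequence: 12 steps (1, 2, 3, 4, 5, 6, 9, 10, 11, 12, 13, 15).

**Steps most likely to fail**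

1. Step 9. The crowded ate complex may form slowly, the di-ortho-substituted aryl group may fail to migrate onto a carbon that already carries an aryl group, or the catalyst may select the alkene face poorly. The fallback uses the 1,2-metallate rearrangement of a lithiated secondary benzylic carbamate with an aryl boronic ester; it sets out from 13 (through 16) and from 5 (through 6) and comes back at 18. Aryllithium 16, made from 13 as in step 9, is added to 6-methylheptanal to give racemic 1-[8-chloro-5,7-bis(methoxymethoxy)-2,2-dimethylchroman-6-yl]-6-methylheptan-1-ol F1. Dess–Martin oxidation gives the ketone 1-[8-chloro-5,7-bis(methoxymethoxy)-2,2-dimethylchroman-6-yl]-6-methylheptan-1-one F2, and reduction with BH3·SMe2 and the (S)-Me-CBS oxazaborolidine gives the (R)-alcohol F3. NaH and i-Pr2NCOCl then give the (R)-N,N-diisopropylcarbamate F4. Separately, 5 is lithiated as in step 3 and 6 is quenched with i-PrOBpin to give the ring B aryl pinacol boronate F5. F4 is lithiated with s-BuLi in Et2O at −78 °C, with retention, to the lithiated carbamate F6; this is possible because ring A has no aromatic C–H left. F6 adds to F5 with retention to give the lithium boronate complex F7. On warming with MgBr2 in MeOH the ring B aryl group shifts from boron to carbon with inversion and the carbamate leaves, giving 18.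

2. Step 10. Fluoride may not reach a boron atom shielded by four ortho substituents, or protonation may occur with partial loss of configuration. The fallback sets out from 18 and comes back at 19, but it gives up the stereochemical information of step 9. Oxidation of 18 with H2O2 and NaOH in THF–water gives the tertiary alcohol (S)-1-[8-chloro-5,7-bis(methoxymethoxy)-2,2-dimethylchroman-6-yl]-1-[5,7-bis(methoxymethoxy)-2,2-dimethylchroman-6-yl]-6-methylheptan-1-ol F8. Ionic hydrogenation with Et3SiH and BF3·OEt2 in CH2Cl2 at −78 °C reduces the doubly benzylic cation to the racemic diarylalkane F9. Preparative chromatography on a chiral stationary phase then separates the enantiomers and delivers 19.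

3. Step 15. Configuration at the α-carbon of the acyl group may be lost through ketene formation from the acid chloride or enolisation of the product ketone on the Lewis acid. The fallback sets out from 23 and comes back at 26. 23 is acylated under the same Friedel–Crafts conditions with inexpensive racemic 2-methylbutanoyl chloride, which gives 26 together with its epimer at the acyl α-carbon, the (2S)-2-methylbutanoyl (1R)-methine compound F10. The two are diastereomers and are separated by preparative HPLC. F10 is recycled by base-mediated equilibration of the ketone α-centre (DBU, THF) and separated again.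

**Further compounds**

F1 | step 9 | racemic 1-[8-chloro-5,7-bis(methoxymethoxy)-2,2-dimethylchroman-6-yl]-6-methylheptan-1-ol | CC(C)CCCCC(O)c1c(OCOC)c(Cl)c2OC(C)(C)CCc2c1OCOC
F2 | step 9 | 1-[8-chloro-5,7-bis(methoxymethoxy)-2,2-dimethylchroman-6-yl]-6-methylheptan-1-one | CC(C)CCCCC(=O)c1c(OCOC)c(Cl)c2OC(C)(C)CCc2c1OCOC
F3 | step 9 | (R)-1-[8-chloro-5,7-bis(methoxymethoxy)-2,2-dimethylchroman-6-yl]-6-methylheptan-1-ol | CC(C)CCCC[C@H](c1c(OCOC)c(Cl)c2OC(C)(C)CCc2c1OCOC)O
F4 | step 9 | (R)-1-[8-chloro-5,7-bis(methoxymethoxy)-2,2-dimethylchroman-6-yl]-6-methylheptyl N,N-diisopropylcarbamate | CC(C)CCCC[C@H](c1c(OCOC)c(Cl)c2OC(C)(C)CCc2c1OCOC)OC(=O)N(C(C)C)C(C)C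
F5 | step 9 | 2-[5,7-bis(methoxymethoxy)-2,2-dimethylchroman-6-yl]-4,4,5,5-tetramethyl-1,3,2-dioxaborolane | CC1(C)OB(OC1(C)C)c1c(OCOC)cc2OC(C)(C)CCc2c1OCOC
F6 | step 9 | α-lithiated carbamate from F4 | CC(C)CCCC[C@]([Li])(c1c(OCOC)c(Cl)c2OC(C)(C)CCc2c1OCOC)OC(=O)N(C(C)C)C(C)C
F7 | step 9 | lithium boronate complex from F6 and F5 | [Li+].CC(C)CCCC[C@]([B-]1(c2c(OCOC)cc3OC(C)(C)CCc3c2OCOC)OC(C)(C)C(C)(C)O1)(c1c(OCOC)c(Cl)c2OC(C)(C)CCc2c1OCOC)OC(=O)N(C(C)C)C(C)C
F8 | step 10 | (S)-1-[8-chloro-5,7-bis(methoxymethoxy)-2,2-dimethylchroman-6-yl]-1-[5,7-bis(methoxymethoxy)-2,2-dimethylchroman-6-yl]-6-methylheptan-1-ol | CC(C)CCCC[C@@](O)(c1c(OCOC)c(Cl)c2OC(C)(C)CCc2c1OCOC)c1c(OCOC)cc2OC(C)(C)CCc2c1OCOC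
F9 | step 10 | racemic 19 | CC(C)CCCCC(c1c(OCOC)c(Cl)c2OC(C)(C)CCc2c1OCOC)c1c(OCOC)cc2OC(C)(C)CCc2c1OCOC
F10 | step 15 | epimer of 26 with (2S)-2-methylbutanoyl group and (1R) methine | CC[C@H](C)C(=O)c1c(O)c([C@H](CCCCC(C)C)c2c(O)c3c(c(C(=O)C(C)C)c2O)OC(C)(C)CC3)c(O)c2c1OC(C)(C)CC2
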